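Start from a leftover: by 5.5 min, Thursday's flask reads 0.164 M of Xp, and its early slope, held steady, promises more than that.

the same everywhere: Xc 0.00500 M
- Thursday's: Xa 0.500 M; Xb 0.600 M
- Saturday's: Xa 0.250 M; Xb 0.350 M
- Monday's: Xa 1.00 M; Xb 0.600 M
- Sunday's: Xa 0.500 M; Xb 0.600 M; time 16 min

| run | time / min | [Xp] / M |
|---|---|---|
| Thursday's run | 0.24 | 0.018 |
| Thursday's run | 0.74 | 0.054 |
| Thursday's run | 1.4 | 0.076 |
| Thursday's run | 2.2 | 0.115 |
| Thursday's run | 3.2 | 0.137 |
| Thursday's run | 4.3 | 0.155 |
| Thursday's run | 5.5 | 0.164 |
| Saturday's run | 0.24 | 0.006 |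
| Saturday's run | 0.74 | 0.012 |
| Saturday's run | 1.4 | 0.024 |
| Saturday's run | 2.2 | 0.037 |
| Saturday's run | 3.2 | 0.044 |
| Saturday's run | 4.3 | 0.053 |
| Saturday's run | 5.5 | 0.058 |
| Monday's run | 0.24 | 0.033 |
| Monday's run | 0.74 | 0.097 |
| Monday's run | 1.4 | 0.154 |
| Monday's run | 2.2 | 0.201 |
| Monday's run | 3.2 | 0.241 |
| Monday's run | 4.3 | 0.258 |
| Monday's run | 5.5 | 0.268 |

(standard deviation of a reading: 0.003 M)

- Overall: Xa + Xb -> Xp, with Xc as catalyst.
- Constant volume, constant temperature.
- An order is taken over about fifteen percent of the charge, up and down.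

- the exponent of [Xa] in the starting rate at the charge of the Thursday's run (at the point where two percent of the Xa have become Xp) (one fixed amount of Xp, the same in the runs compared)
- the exponent of [Xb] in the starting rate at the charge of the Thursday's run (at the point where two percent of the Xa have become Xp)
- Xp in the Sunday's run at 16 min, as a share of the Xa charged

Read the rate first. Doubling Xa gives Monday's early slope about twice Thursday's. Thursday's reading at 2.2 min stands 3.11 times Saturday's, against a ratio of charge products of 3.43. So take both exponents as one, with rate = k[Xa][Xb]. Monday's first slope, at mid-interval amounts, gives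

k = 0.250 M⁻¹ min⁻¹

Now integrate. With charges a and b, the amount turned is

s = (a − gb)/(1 − g), g = (a/b)exp(−(b − a)kt)

For Thursday's flask at 5.5 min this gives 0.235 M, more than the reading. Assume the shortfall is Xp leaving at first order and returning neither Xa nor Xb. Divide it by the area under Thursday's curve, 37.0 M·s:

d = (s − [Xp])/area = 0.114 min⁻¹

Call d the drain constant, the share of Xp lost per minute; its time is 8.77 min.

Sunday's charge is Thursday's, so continue from that last reading. Let P be the amount of Xp at the start of a leg of length T, with mean inflow r: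

P(end) = P e^(−dT) + r(1 − e^(−dT))/d

With s reaching 0.373 M at 16 min, one leg gives 0.130 M. The weak link is that flat inflow. Reforge it with two legs of 5.25 min, where s at the joint is 0.324 M. The inflows are 0.0171 M min⁻¹, then 9.31 mM min⁻¹. Xp passes 0.158 M and ends at 0.123 M, so I commit to 24.7 % of the Xa charged.

The forecast puts the exponents at 1.05 and 1.05, against my ones, and Sunday's flask at 34.8 %, higher than my figure, on the grounds that “this is a reversible approach to equilibrium, not catalyst death”.

Sunday's flask gives 24.9 %, and at Thursday's charge the exponents are 1.0 in Xa and 1.0 in Xb.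

    2 Xc ⇌ Xc2, settled at all times (109.0 M⁻¹)
    Xc2 + Xa + Xb → Xp + Xc2 (253.2 M⁻² min⁻¹)
    Xp → J (0.1110 min⁻¹)

A fit with the main steps alone leaves a root mean square residual of 6.4 in units of the scatter. Use d on Sunday's flask at 16 min: inflow is about 7.17 mM min⁻¹ and outflow 0.0142 M min⁻¹, so by this reckoning Xp leaves faster than it arrives at that moment. Monday's shortfall is 0.120 M over an area of 64.3 M·s, which reads a drain constant of 0.112 min⁻¹.

Readings and results were computed for substances that don't exist; the scatter is artificial.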